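**Plan**

- Labels: ring A is the 5-hydroxy-1,3-phenylene ring. Ring B is the 2,5-dihydroxy-1,3-phenylene ring (B1 ether oxygen, B2 OH, B3 chain, B5 OH). The chain runs from C1 (on B3) to C14 (on ring A).
- Retrosynthesis: the two O-methyl groups and a C1 ketone are added back. The B3–C1 bond is then cut by returning the acyl carbon to the B2 oxygen, which gives a 21-membered aryl ester lactone. Next the ester O–C1 bond, the ring A–C14 bond and the B1–O ether bond are cut, leaving a C14 alkynoic acid, 3-bromo-5-methoxyphenol and 2-fluoro-4-methoxybenzaldehyde.
- Enabling feature: B2 lies between B1 and B3, so C1 can sit on the B2 oxygen as an ester and then move to B3, the only ortho carbon that bears hydrogen (the para carbon B5 is oxygenated).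
- Forward order: C14 acid; diaryl ether by SNAr and B2 oxygen by Baeyer–Villiger oxidation; chain joined to ring A by Sonogashira coupling and saturated; the single macrocycle closed first as the lactone and then converted into the carbocyclic ring by the O→C acyl shift; ketone reduction and demethylation.
- Stereochemistry: the target has no stereocentre and no stereogenic double bond, so nothing has to be set.

Key step: step 7

**Route**

Step 1
Reactants: 1 12-bromododecanoic acid
Product: 2 tetradec-13-ynoic acid
Conditions: LiC≡CH·H2NCH2CH2NH2 (3 equiv), DMSO, 10 °C → rt; then aq HCl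
Reagents that add atoms: lithium acetylide–ethylenediamine complex, [Li+].[C-]#C.NCCN
Why: SN2 alkylation of lithium acetylide by the primary bromide in DMSO, with the carboxylate formed by the first equivalent of reagent remaining inert, is a standard way to make ω-alkynoic acids.

Step 2
Reactants: 3 3-bromo-5-methoxyphenol; 4 2-fluoro-4-methoxybenzaldehyde
Product: 5 2-(3-bromo-5-methoxyphenoxy)-4-methoxybenzaldehyde
Conditions: K2CO3, DMF, 120 °C
Reagents that add atoms: none
Why: Nucleophilic aromatic substitution (SNAr), in which the ortho formyl group stabilises the Meisenheimer adduct so that the phenoxide of 3 displaces fluoride while the unactivated aryl bromide is untouched.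

Step 3
Reactants: 5 2-(3-bromo-5-methoxyphenoxy)-4-methoxybenzaldehyde
Product: 7 2-(3-bromo-5-methoxyphenoxy)-4-methoxyphenol, via aryl formate 6 (not isolated)
Conditions: mCPBA, CH2Cl2, rt; then K2CO3 (cat.), MeOH, rt
Reagents that add atoms: mCPBA (3-chloroperoxybenzoic acid), OOC(=O)c1cccc(Cl)c1
Why: Baeyer–Villiger (Dakin-type) oxidation, in which the electron-rich aryl group (ortho aryloxy, para methoxy) migrates in the Criegee adduct in preference to hydrogen and the resulting formate is removed by methanolysis.

Step 4
Reactants: 7 2-(3-bromo-5-methoxyphenoxy)-4-methoxyphenol; 2 tetradec-13-ynoic acid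
Product: 8 14-[3-(2-hydroxy-5-methoxyphenoxy)-5-methoxyphenyl]tetradec-13-ynoic acid
Conditions: Pd(PPh3)2Cl2 (5 mol %), CuI (10 mol %), Et3N, DMF, 70 °C, degassed
Reagents that add atoms: none
Why: Sonogashira coupling of the aryl bromide (its oxygen substituents are meta and do not retard oxidative addition) with the terminal alkyne, the phenol and the carboxylic acid being carried as their ammonium salts.

Step 5
Reactants: 8 14-[3-(2-hydroxy-5-methoxyphenoxy)-5-methoxyphenyl]tetradec-13-ynoic acid
Product: 9 14-[3-(2-hydroxy-5-methoxyphenoxy)-5-methoxyphenyl]tetradecanoic acid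
Conditions: H2 (1 atm), Pd/C (10 %), EtOAc–MeOH, rt
Reagents that add atoms: none
Why: Heterogeneous catalytic hydrogenation should saturate the aryl alkyne fully, since the molecule now holds no halide or benzylic C–O bond and the diaryl ether and methyl ethers are inert.

Step 6
Reactants: 9 14-[3-(2-hydroxy-5-methoxyphenoxy)-5-methoxyphenyl]tetradecanoic acid
Product: 11 21-membered aryl ester macrolactone (1^5,3^5-dimethoxy-2,4-dioxa-1(1,3),3(1,2)-dibenzenacyclooctadecaphan-5-one; the B2 oxygen is acylated by the chain carboxyl), via mixed anhydride 10 (not isolated)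
Conditions: 2,4,6-Cl3C6H2COCl, Et3N, THF, rt; then syringe-pump addition to DMAP, toluene, 90 °C (final 1 mM)
Reagents that add atoms: none
Why: Yamaguchi macrolactonisation, in which DMAP takes the unhindered aliphatic acyl group from the mixed anhydride and passes it to the phenol, and high dilution with a long flexible chain should favour the unstrained 21-membered ring over oligomers.

Step 7
Reactants: 11 21-membered aryl ester macrolactone
Product: 13 21-membered ortho-hydroxyaryl ketone (3^2-hydroxy-1^5,3^5-dimethoxy-2-oxa-1,3(1,3)-dibenzenacycloheptadecaphan-4-one), via dienone tautomer 12 (not isolated)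
Conditions: hν (254 nm, low-pressure Hg lamp, quartz), degassed cyclohexane (1 mM), Ar, rt; run to partial conversion and resubmit recovered 11
Reagents that add atoms: none
Why: Excitation of the ring B aryl ester breaks the ArO–C(=O) bond homolytically into a phenoxyl radical and an acyl radical that cannot separate because the chain still ties the acyl end to ring A; the acyl radical recombines at B3 to give dienone 12, which enolises to the hydrogen-bonded hydroxy ketone 13. The closest known reaction is the photo-Fries rearrangement of aryl esters, which has also been run on macrocyclic aryl lactones to make bridged aryl ketones. The new 21-membered carbocyclic ether ring closes by radical–radical C–C coupling across the opened lactone, formally a 1,3 O→C acyl shift, and the ring size stays at 21 because the ester oxygen leaves the ring as B3 enters it. No stereocentre remains in 13, since the sp3 carbon of 12 is lost on enolisation. The step needs migration to one carbon only: the other ortho carbon (B1) carries the aryloxy group and the para carbon (B5) the methoxy group, so coupling there gives dienones that cannot tautomerise and fall back to the radical pair, and ring A is never a radical site. Once formed, 13 should be shielded from further photochemistry by fast excited-state proton transfer in the chelated ketone.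

Step 8
Reactants: 13 21-membered ortho-hydroxyaryl ketone
Product: 14 1^5,3^5-dimethoxy-2-oxa-1,3(1,3)-dibenzenacycloheptadecaphan-3^2-ol (the dimethyl ether of the target)
Conditions: Et3SiH (5 equiv), CF3CO2H, CH2Cl2, 0 °C → rt
Reagents that add atoms: none
Why: Ionic hydrogenation, in which the protonated aryl ketone accepts hydride from the silane and the resulting ortho-hydroxybenzyl cation, stabilised by the adjacent phenol oxygen, accepts a second hydride to leave the methylene group.

Step 9
Reactants: 14 dimethyl ether of the target
Product: 15 2-oxa-1,3(1,3)-dibenzenacycloheptadecaphane-1^5,3^2,3^5-triol (target)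
Conditions: BBr3 (6 equiv), CH2Cl2, −78 °C → rt; then degassed H2O, Ar
Reagents that add atoms: none
Why: Lewis acid-mediated aryl methyl ether cleavage, in which boron coordinates each methoxy oxygen and bromide attacks the methyl carbon by SN2, while the diaryl ether has no carbon open to such attack and should survive.

**Compound list**

1 | 12-bromododecanoic acid | OC(=O)CCCCCCCCCCCBr | starting material
2 | tetradec-13-ynoic acid | OC(=O)CCCCCCCCCCCC#C | intermediate
3 | 3-bromo-5-methoxyphenol | COc1cc(O)cc(Br)c1 | starting material
4 | 2-fluoro-4-methoxybenzaldehyde | COc1ccc(C=O)c(F)c1 | starting material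
5 | 2-(3-bromo-5-methoxyphenoxy)-4-methoxybenzaldehyde | COc1cc(Br)cc(Oc2cc(OC)ccc2C=O)c1 | intermediate
6 | 2-(3-bromo-5-methoxyphenoxy)-4-methoxyphenyl formate | COc1cc(Br)cc(Oc2cc(OC)ccc2OC=O)c1 | intermediate (not isolated)
7 | 2-(3-bromo-5-methoxyphenoxy)-4-methoxyphenol | COc1cc(Br)cc(Oc2cc(OC)ccc2O)c1 | intermediate
8 | 14-[3-(2-hydroxy-5-methoxyphenoxy)-5-methoxyphenyl]tetradec-13-ynoic acid | COc1cc(C#CCCCCCCCCCCCC(=O)O)cc(Oc2cc(OC)ccc2O)c1 | intermediate
9 | 14-[3-(2-hydroxy-5-methoxyphenoxy)-5-methoxyphenyl]tetradecanoic acid | COc1cc(CCCCCCCCCCCCCC(=O)O)cc(Oc2cc(OC)ccc2O)c1 | intermediate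
10 | mixed anhydride of 9 with 2,4,6-trichlorobenzoic acid | COc1cc(CCCCCCCCCCCCCC(=O)OC(=O)c3c(Cl)cc(Cl)cc3Cl)cc(Oc2cc(OC)ccc2O)c1 | intermediate (not isolated)
11 | 21-membered aryl ester macrolactone (1^5,3^5-dimethoxy-2,4-dioxa-1(1,3),3(1,2)-dibenzenacyclooctadecaphan-5-one) | COc1cc2cc(c1)Oc1cc(OC)ccc1OC(=O)CCCCCCCCCCCCC2 | intermediate
12 | dienone tautomer of 13 (6-acylcyclohexa-2,4-dienone form of ring B; transient, racemic at the sp3 carbon) | COc1cc2cc(c1)OC1=CC(OC)=CC(C1=O)C(=O)CCCCCCCCCCCCC2 | intermediate (not isolated)
13 | 21-membered ortho-hydroxyaryl ketone (3^2-hydroxy-1^5,3^5-dimethoxy-2-oxa-1,3(1,3)-dibenzenacycloheptadecaphan-4-one) | COc1cc2cc(c1)Oc1cc(OC)cc(c1O)C(=O)CCCCCCCCCCCCC2 | intermediate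
14 | 1^5,3^5-dimethoxy-2-oxa-1,3(1,3)-dibenzenacycloheptadecaphan-3^2-ol | COc1cc2cc(c1)Oc1cc(OC)cc(c1O)CCCCCCCCCCCCCC2 | intermediate
15 | 2-oxa-1,3(1,3)-dibenzenacycloheptadecaphane-1^5,3^2,3^5-triol | Oc1cc2cc(c1)Oc1cc(O)cc(c1O)CCCCCCCCCCCCCC2 | target

**Step count and risks**

Total: 9 steps. Longest linear sequence: 8 steps (steps 2 to 9, from 3 and 4). Step 1 is a one-step side branch.

Steps most likely to fail:

1. Step 7 (photochemical acyl shift). The tethered radical pair may lose carbon monoxide or abstract hydrogen instead of coupling at carbon. The diaryl ether chromophore may undergo its own photocleavage. Light absorption by the product may stall conversion. The fallback keeps the same O→C acyl shift but runs it as an anionic Fries rearrangement triggered by halogen–lithium exchange. It sets out from 9 and comes back at 13. Amine-mediated ortho-bromination of the ring B phenol (Br2, t-BuNH2, toluene, −78 °C) delivers bromine through the phenol hydrogen bond to the only free ortho carbon. This should spare the electron-rich ring A and give 14-[3-(3-bromo-2-hydroxy-5-methoxyphenoxy)-5-methoxyphenyl]tetradecanoic acid F1. Lactonisation under the conditions of step 6 gives the bromo macrolactone F2. With t-BuLi (2 equiv, THF, −100 °C) the bromine is exchanged and the aryllithium takes the acyl group from the neighbouring ester oxygen, giving 13 after protonation.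

2. Step 6 (macrolactonisation on a phenol). Intermolecular acyl transfer to oligomers, and aroyl transfer from the wrong carbonyl of the mixed anhydride to the ortho-substituted phenol, may outrun ring closure. The fallback forms the ester between two molecules and closes the ring at a C=C bond. It sets out from 7 and 2 and comes back at 11. Lindlar semi-hydrogenation of 2 (Pd on CaCO3 poisoned with Pb(OAc)2, quinoline, H2) gives tetradec-13-enoic acid F3. Suzuki–Miyaura coupling of 7 with vinylboronic acid pinacol ester (Pd(dppf)Cl2, K2CO3, dioxane–H2O, 80 °C) gives 2-(3-ethenyl-5-methoxyphenoxy)-4-methoxyphenol F4. Steglich esterification of F4 with F3 (DCC, DMAP, CH2Cl2) gives 2-(3-ethenyl-5-methoxyphenoxy)-4-methoxyphenyl tetradec-13-enoate F5. Ring-closing metathesis with the second-generation Grubbs catalyst, RuCl2(=CHPh)(PCy3)(H2IMes), in CH2Cl2 at 40 °C and 1 mM releases ethylene and closes the 21-membered lactone as the styrenyl alkene F6. Hydrogenation (H2, Pd/C) erases the alkene geometry and gives 11.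

3. Step 8 (ionic hydrogenation). In CF3CO2H the ortho-hydroxybenzyl cation may be captured across the ring by the electron-rich ring A (transannular Friedel–Crafts alkylation), or reduction may stop at the carbinol. The fallback avoids any carbocation. It sets out from 13 and comes back at 14. ClCO2Et and Et3N in THF at 0 °C convert the chelated phenol into the aryl ethyl carbonate F7. NaBH4 in THF–H2O then reduces the ketone, the carbonate shifts to the benzylic oxygen and is expelled to an ortho-quinone methide, and this takes a second hydride to give 14 under basic conditions.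

**Further compounds**

F1 | step 7 | 14-[3-(3-bromo-2-hydroxy-5-methoxyphenoxy)-5-methoxyphenyl]tetradecanoic acid | COc1cc(CCCCCCCCCCCCCC(=O)O)cc(Oc2cc(OC)cc(Br)c2O)c1
F2 | step 7 | bromo macrolactone (11 with bromine on ring B ortho to the ester oxygen) | COc1cc2cc(c1)Oc1cc(OC)cc(Br)c1OC(=O)CCCCCCCCCCCCC2
F3 | step 6 | tetradec-13-enoic acid | OC(=O)CCCCCCCCCCCC=C
F4 | step 6 | 2-(3-ethenyl-5-methoxyphenoxy)-4-methoxyphenol | COc1cc(C=C)cc(Oc2cc(OC)ccc2O)c1
F5 | step 6 | 2-(3-ethenyl-5-methoxyphenoxy)-4-methoxyphenyl tetradec-13-enoate | C=CCCCCCCCCCCCC(=O)Oc1ccc(OC)cc1Oc1cc(OC)cc(C=C)c1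
F6 | step 6 | unsaturated macrolactone (11 with a C13=C14 double bond next to ring A; E isomer drawn, either geometry serves) | O=C1CCCCCCCCCCC/C=C/c2cc(OC)cc(c2)Oc2cc(OC)ccc2O1
F7 | step 8 | ethyl carbonate of 13 (B2 oxygen carries CO2Et) | COc1cc2cc(c1)Oc1cc(OC)cc(c1OC(=O)OCC)C(=O)CCCCCCCCCCCCC2
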